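The readings are calculated on assumed constants; the scatter is artificial.

- Raising the free catalyst by a factor of 1.53, from epsilon to eta, moves the reading at 0.667 h by 17 percentage points, far more than a factor of 2.23 in capture agent moves it from beta to gamma at that time, 1.4 points.

| setting | epsilon | beta | gamma | eta | ochre | blue | grey | red |
|---|---|---|---|---|---|---|---|---|
| substrate | 0.28 M | 0.28 M | 0.28 M | 0.28 M | 0.28 M | 0.28 M | 0.28 M | 0.28 M (fed, over 3.00 h) |
| coupling partner | 0.308 M | 0.308 M | 0.308 M | 0.308 M | 0.308 M (fed, over 3.00 h) | 0.308 M | 0.308 M | 0.308 M |
| capture agent | 0.014 M | 0.0094 M | 0.021 M | 0.014 M | 0.0140 M | 0.0140 M | 0.0140 M | 0.0140 M |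
| free catalyst | 0.17 mM | 0.17 mM | 0.17 mM | 0.26 mM | 0.17 mM | 0.17 mM | 0.17 mM | 0.17 mM |
| remark | run made earlier | run made earlier | run made earlier | run made earlier | all but coupling partner at the start; coupling partner goes in evenly over 3.00 h, the run ends at 3.0 h | a closed flask charged with all of it at once and left for 3.0 h | one stirred flow tank at steady state, fed with the mixture as stated, mean residence time 3.0 h | a stirred flask in which substrate is dosed at a steady rate over 3.00 h without added volume, worked up at 3.0 h |
| time |  |  |  |  | 3.0 h | 3.0 h |  | 3.0 h |

| run | time / h | product / % |
|---|---|---|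
| epsilon | 0.667 | 39.1 |
| epsilon | 1.33 | 68.3 |
| epsilon | 2.00 | 83.4 |
| epsilon | 2.50 | 90.5 |
| epsilon | 3.00 | 93.0 |
| beta | 0.200 | 9.8 |
| beta | 0.667 | 39.9 |
| beta | 1.00 | 56.3 |
| beta | 1.50 | 72.8 |
| beta | 2.50 | 90.8 |
| gamma | 0.200 | 10.0 |
| gamma | 0.333 | 19.7 |
| gamma | 0.667 | 38.5 |
| gamma | 1.33 | 66.9 |
| gamma | 2.50 | 87.8 |
| eta | 0.200 | 17.9 |
| eta | 0.333 | 29.8 |
| eta | 0.667 | 55.6 |
| eta | 1.33 | 84.1 |
| eta | 2.50 | 94.6 |

(standard deviation of a reading: 0.5 percentage points)

- the stated concentrations are those of everything mixed, before any reaction; amounts are the same in each set-up
- the feed brings no volume worth counting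
- the earlier runs were made in a closed, stirred flask

1. the set-up with the highest amount of product at the outlet or at the end, in percent of the substrate put in ("none" if the first two lie within 2 percentage points) (ochre / blue / grey / red / none)
2. amount of product at the outlet or at the end, in percent of the substrate put in, ochre
3. amount of product at the outlet or at the end, in percent of the substrate put in, blue
4. amount of product at the outlet or at the end, in percent of the substrate put in, grey
5. amount of product at the outlet or at the end, in percent of the substrate put in, red

- Free catalyst must be known well for the pace, but the four set-ups keep epsilon's 0.17 mM, and blue repeats epsilon, which reads 93.0% at 3.00 h.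
- Capture agent shows late: at 2.50 h gamma reads 2.7 points below epsilon.
- No earlier run varies the coupling partner, so its weight is unread, and that doubt sits on ochre and red, where dosing shifts it against the substrate.
- I define s = 5.00%, the capture share: the part of the substrate charge that capture agent takes away if it takes one substrate each and is itself used up, as limiting reagent of that side path.
- On those terms the product ceiling is 1 − s = 95.0%, and at this share it stands above the highest reading, eta's 94.6%.
- My own commitment is blue at about 93.0% and best, 2 points below that ceiling.
- The forecast gives 85% for ochre, 93% for blue, 72% for grey and 65% for red, so blue is best; for ochre it expects “some loss at low partner concentration”.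
- The simulation gives 73.0% for ochre, 93.0% for blue, 71.4% for grey and 69.2% for red, so blue is best, and ochre lies 12 points below the forecast.

    substrate + free catalyst → free catalyst + open intermediate (k = 290 /M/min)
    free catalyst + open intermediate ⇌ catalyst intermediate (K = 170 /M, k = 850 /M/min)
    coupling partner + catalyst intermediate → free catalyst + product (k = 130 /M/min)
    open intermediate + capture agent → trapped intermediate (k = 1.40 /M/min)

- At 3.00 h ochre holds 5.00% trapped intermediate, matching s, with capture agent at 0%. Its 22 points below the ceiling stand as 11.9% substrate, 10.0% open intermediate and 0.0342% catalyst intermediate, and at 30.0 h ochre holds 95.0% product. Red's neighbour with 0.056 M capture agent has a share of 20.0%, so a ceiling of 80.0% once that agent is used up. With 8.4% of its capture agent left, that share gives 18.3% trapped, and this neighbour holds 18.3% trapped intermediate beside 59.2% product.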